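**Plan**

- Enabling feature: the central benzene ring (chromene C4a–C8a) is a resorcinol. Oxygens at C7 and C8a flank C8–H, and C4a, C5 and C6 carry three contiguous carbon substituents. This maps onto a 1-methoxy-1,3-bis(silyloxy)diene (C6, C7, C8, C8a) and an alkyne (C5, C4a).
- Retrosynthesis: remove the aryl MOM ether, take C3=C4 back to the chroman-4-one, cut O1–C2 (oxa-Michael), then cut C5–C6 and C4a–C8a of the benzene ring into diene 15 and ynone 10.
- Ynone 10 is cut at the carbinol C–C bond (acetylide + 3-methylbut-2-enal) and the benzofuran at O1–C2 and C3–C3a (salicylaldehyde + chloroacetone). Diene 15 is cut at the prenyl–CH2 bond (acetoacetate dianion + prenyl bromide).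
- Forward ring order: benzofuran (step 2), central benzene ring (step 9), pyran (step 10). The prenyl group and all five pyran carbons arrive with the two cycloaddition partners.
- Stereochemistry: the target has no stereocentre and no stereogenic alkene. The stereocentres of 9, 16 and 19 are transient and need no control.

Key step: step 9

Remark: the target SMILES carries no stereodescriptor and the molecule is achiral, so "single enantiomer" means the compound itself and no asymmetric step is required.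

**Route**

Step 1
Reactants: 1 2,4-dihydroxybenzaldehyde
Product: 2 2-hydroxy-4-(methoxymethoxy)benzaldehyde
Conditions: MOMCl (1.05 equiv), K2CO3 (1.5 equiv), acetone, 0 °C to rt
Reagents that add atoms: chloromethyl methyl ether, COCCl
Why: Selective O-alkylation (Williamson-type MOM protection) should occur at the 4-OH, which is the more acidic phenol and is not held in the hydrogen bond to the aldehyde that deactivates the 2-OH.

Step 2
Reactants: 2 2-hydroxy-4-(methoxymethoxy)benzaldehyde; 3 chloroacetone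
Product: 5 1-[6-(methoxymethoxy)-1-benzofuran-2-yl]ethan-1-one, via 4-(methoxymethoxy)-2-(2-oxopropoxy)benzaldehyde 4 (not isolated)
Conditions: K2CO3 (2.5 equiv), MeCN, reflux
Reagents that add atoms: none
Why: Rap–Stoermer condensation: O-alkylation of the phenoxide by chloroacetone gives ether 4, whose ketone α-CH2 undergoes intramolecular aldol condensation with the neighbouring aldehyde, and dehydration aromatises the furan ring; the MOM ether is inert to carbonate.

Step 3
Reactants: 5 1-[6-(methoxymethoxy)-1-benzofuran-2-yl]ethan-1-one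
Product: 7 2-ethynyl-6-(methoxymethoxy)-1-benzofuran, via diethyl 1-[6-(methoxymethoxy)-1-benzofuran-2-yl]ethenyl phosphate 6 (not isolated)
Conditions: LDA (1.1 equiv), THF, −78 °C; ClP(O)(OEt)2, −78 °C to rt; then LDA (2.3 equiv), THF, −78 °C to rt; H2O
Reagents that add atoms: diethyl chlorophosphate, CCOP(=O)(Cl)OCC (its atoms are present in intermediate 6 only; none remain in 7)
Why: Methyl ketone to terminal alkyne by O-phosphorylation of the kinetic lithium enolate and LDA-induced β-elimination of the enol phosphate, a standard sequence for aryl methyl ketones; the MOM ether and the benzofuran tolerate amide bases at low temperature.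

Step 4
Reactants: 7 2-ethynyl-6-(methoxymethoxy)-1-benzofuran; 8 3-methylbut-2-enal
Product: 9 1-[6-(methoxymethoxy)-1-benzofuran-2-yl]-5-methylhex-4-en-1-yn-3-ol (racemic)
Conditions: n-BuLi (1.05 equiv), THF, −78 °C; then 8, −78 to −20 °C; H2O
Reagents that add atoms: none
Why: 1,2-Addition of a lithium acetylide to an enal; the hard acetylide should add to the carbonyl only, and the new carbinol stereocentre is formed as a racemate and removed in step 5.

Step 5
Reactants: 9 1-[6-(methoxymethoxy)-1-benzofuran-2-yl]-5-methylhex-4-en-1-yn-3-ol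
Product: 10 1-[6-(methoxymethoxy)-1-benzofuran-2-yl]-5-methylhex-4-en-1-yn-3-one
Conditions: activated MnO2 (15 equiv), CH2Cl2, rt
Reagents that add atoms: none
Why: MnO2 oxidation of a doubly activated (propargylic and allylic) secondary alcohol under neutral conditions should give the cross-conjugated ynone without touching the MOM ether or the alkenes.

Step 6
Reactants: 11 methyl acetoacetate; 12 1-bromo-3-methylbut-2-ene
Product: 13 methyl 7-methyl-3-oxooct-6-enoate
Conditions: NaH (1.1 equiv), THF, 0 °C; n-BuLi (1.05 equiv), 0 °C; then 12, 0 °C to rt; 1 M HCl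
Reagents that add atoms: none
Why: γ-Alkylation of the acetoacetate dianion: the more basic terminal carbanion reacts by SN2 with the primary allylic bromide, leaving the stabilised enolate untouched.

Step 7
Reactants: 13 methyl 7-methyl-3-oxooct-6-enoate
Product: 14 methyl 7-methyl-3-(trimethylsilyloxy)octa-2,6-dienoate (C2=C3 geometry not controlled)
Conditions: TMSCl (1.5 equiv), Et3N (1.6 equiv), toluene, rt; filter, concentrate
Reagents that add atoms: chlorotrimethylsilane, C[Si](C)(C)Cl
Why: O-Silylation of the β-keto ester enol with amine base is the standard first stage of bis(silyloxy)diene synthesis; both geometric isomers converge in step 8.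

Step 8
Reactants: 14 methyl 7-methyl-3-(trimethylsilyloxy)octa-2,6-dienoate
Product: 15 (3Z)-1-methoxy-7-methyl-1,3-bis(trimethylsilyloxy)octa-1,3,6-triene
Conditions: LDA (1.3 equiv), THF, −78 °C; TMSCl (1.5 equiv), −78 to 20 °C; hexane, filtration under Ar; used at once
Reagents that add atoms: chlorotrimethylsilane, C[Si](C)(C)Cl
Why: γ-Deprotonation of the silyloxy enoate and O-silylation of the ester dienolate give the ketene-acetal diene; the (3Z) geometry, with the prenyl CH2 cis to the silyloxy group, is the usual outcome for 4-alkyl dienes of this class.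

Step 9
Reactants: 15 (3Z)-1-methoxy-7-methyl-1,3-bis(trimethylsilyloxy)octa-1,3,6-triene; 10 1-[6-(methoxymethoxy)-1-benzofuran-2-yl]-5-methylhex-4-en-1-yn-3-one
Product: 17 1-{2,4-dihydroxy-6-[6-(methoxymethoxy)-1-benzofuran-2-yl]-5-(3-methylbut-2-en-1-yl)phenyl}-3-methylbut-2-en-1-one, via 1-{6-methoxy-2-[6-(methoxymethoxy)-1-benzofuran-2-yl]-3-(3-methylbut-2-en-1-yl)-4,6-bis(trimethylsilyloxy)cyclohexa-1,4-dien-1-yl}-3-methylbut-2-en-1-one 16 (not isolated)
Conditions: 15 (2.5 equiv), toluene (ca. 1 M), 90 °C, sealed tube, Ar; then THF/1 M aq. HCl, 0 °C, 15 min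
Reagents that add atoms: none
Why: The electron-rich diene 15 and the electron-poor alkyne of 10 combine in a normal-demand, strongly asynchronous [4+2] cycloaddition: the prenyl-bearing terminus C4 of 15 (largest HOMO coefficient) bonds to the alkyne carbon β to the carbonyl, which carries the benzofuran (future C6–C5 bond), and the ketene-acetal carbon C1 bonds to the α-carbon (future C8a–C4a bond), giving cyclohexa-1,4-diene 16. The closest known reaction type is the Diels–Alder/aromatisation of 1-alkoxy-1,3-bis(silyloxy)buta-1,3-dienes with acetylenic ketones and esters to give resorcinols. The six-membered carbocycle closes in the cycloaddition itself (suprafacial 4π+2π), after which cold dilute acid cleaves the Si–O bonds, the C(OMe)(OH) hemiketal expels methanol and the dienone enolises to the aromatic resorcinol 17. No stereocentre is set: the two sp3 ring carbons of 16 form as a diastereomer mixture and both become aromatic carbons. The step needs regioselectivity and [4+2] rather than [3+3] periselectivity; the first follows from the matched polarisation (nucleophilic diene C4, electrophilic ynone β-carbon), the second from Lewis-acid-free thermal conditions, under which diene C2 should not engage the ketone carbonyl. Chemoselectivity for the alkyne over the β,β-dimethyl enone C=C rests on the low dienophilicity of a trisubstituted alkene, and the (3Z) geometry of 15 places the prenyl CH2 outside the s-cis diene so that the hindered terminus can reach the alkyne.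

Step 10
Reactants: 17 1-{2,4-dihydroxy-6-[6-(methoxymethoxy)-1-benzofuran-2-yl]-5-(3-methylbut-2-en-1-yl)phenyl}-3-methylbut-2-en-1-one
Product: 18 7-hydroxy-5-[6-(methoxymethoxy)-1-benzofuran-2-yl]-2,2-dimethyl-6-(3-methylbut-2-en-1-yl)-2,3-dihydro-4H-chromen-4-one
Conditions: K2CO3 (0.3 equiv), MeOH, rt
Reagents that add atoms: none
Why: Base-catalysed intramolecular oxa-Michael addition (6-endo-trig): only the phenoxide ortho to the acyl group can reach the enone β-carbon, and the gem-dimethyl group (Thorpe–Ingold effect) should favour the closed 2,2-dimethylchromanone.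

Step 11
Reactants: 18 7-hydroxy-5-[6-(methoxymethoxy)-1-benzofuran-2-yl]-2,2-dimethyl-6-(3-methylbut-2-en-1-yl)-2,3-dihydro-4H-chromen-4-one
Product: 19 5-[6-(methoxymethoxy)-1-benzofuran-2-yl]-2,2-dimethyl-6-(3-methylbut-2-en-1-yl)-3,4-dihydro-2H-chromene-4,7-diol (racemic)
Conditions: LiAlH4 (3 equiv), THF, 0 °C to rt; aq. Rochelle salt
Reagents that add atoms: none
Why: Hydride reduction of the aryl ketone; LiAlH4 in excess is chosen because the free 7-OH consumes hydride and its phenoxide deactivates the carbonyl, while the MOM ether, benzofuran and isolated alkene are inert, and the new C4 stereocentre is racemic and removed in step 12.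

Step 12
Reactants: 19 5-[6-(methoxymethoxy)-1-benzofuran-2-yl]-2,2-dimethyl-6-(3-methylbut-2-en-1-yl)-3,4-dihydro-2H-chromene-4,7-diol
Product: 20 5-[6-(methoxymethoxy)-1-benzofuran-2-yl]-2,2-dimethyl-6-(3-methylbut-2-en-1-yl)-2H-chromen-7-ol
Conditions: PPTS (0.1 equiv), toluene, 4 Å MS, 60 °C
Reagents that add atoms: none
Why: Acid-catalysed E1 dehydration: the C4 cation is stabilised by the ring oxygen (ortho) and the 7-OH (para), so a weak acid in an aprotic solvent should suffice and should spare the MOM ether and the prenyl group.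

Step 13
Reactants: 20 5-[6-(methoxymethoxy)-1-benzofuran-2-yl]-2,2-dimethyl-6-(3-methylbut-2-en-1-yl)-2H-chromen-7-ol
Product: 21 cathafuran C, 5-(6-hydroxy-1-benzofuran-2-yl)-2,2-dimethyl-6-(3-methylbut-2-en-1-yl)-2H-chromen-7-ol
Conditions: conc. HCl (to ca. 0.5 M), MeOH, 40 °C, short reaction time; NaHCO3
Reagents that add atoms: none
Why: Acid-catalysed methanolysis of the aryl methoxymethyl acetal, the standard unmasking of MOM-protected prenylated phenols; mild temperature and short exposure are chosen to spare the ortho-prenylphenol and the chromene.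

**Compound list**

1 | 2,4-dihydroxybenzaldehyde | O=Cc1ccc(O)cc1O | starting material
2 | 2-hydroxy-4-(methoxymethoxy)benzaldehyde | COCOc1ccc(C=O)c(O)c1 | intermediate
3 | chloroacetone | CC(=O)CCl | starting material
4 | 4-(methoxymethoxy)-2-(2-oxopropoxy)benzaldehyde (not isolated) | CC(=O)COc1cc(OCOC)ccc1C=O | intermediate
5 | 1-[6-(methoxymethoxy)-1-benzofuran-2-yl]ethan-1-one | CC(=O)c1cc2ccc(OCOC)cc2o1 | intermediate
6 | diethyl 1-[6-(methoxymethoxy)-1-benzofuran-2-yl]ethenyl phosphate (not isolated) | C=C(OP(=O)(OCC)OCC)c1cc2ccc(OCOC)cc2o1 | intermediate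
7 | 2-ethynyl-6-(methoxymethoxy)-1-benzofuran | C#Cc1cc2ccc(OCOC)cc2o1 | intermediate
8 | 3-methylbut-2-enal | CC(C)=CC=O | starting material
9 | 1-[6-(methoxymethoxy)-1-benzofuran-2-yl]-5-methylhex-4-en-1-yn-3-ol (racemic) | CC(C)=CC(O)C#Cc1cc2ccc(OCOC)cc2o1 | intermediate
10 | 1-[6-(methoxymethoxy)-1-benzofuran-2-yl]-5-methylhex-4-en-1-yn-3-one | CC(C)=CC(=O)C#Cc1cc2ccc(OCOC)cc2o1 | intermediate
11 | methyl acetoacetate | CC(=O)CC(=O)OC | starting material
12 | 1-bromo-3-methylbut-2-ene | CC(C)=CCBr | starting material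
13 | methyl 7-methyl-3-oxooct-6-enoate | CC(C)=CCCC(=O)CC(=O)OC | intermediate
14 | methyl 7-methyl-3-(trimethylsilyloxy)octa-2,6-dienoate (C2=C3 geometry not controlled) | CC(C)=CCCC(O[Si](C)(C)C)=CC(=O)OC | intermediate
15 | (3Z)-1-methoxy-7-methyl-1,3-bis(trimethylsilyloxy)octa-1,3,6-triene | CC(C)=CC/C=C(O[Si](C)(C)C)/C=C(OC)O[Si](C)(C)C | intermediate
16 | 1-{6-methoxy-2-[6-(methoxymethoxy)-1-benzofuran-2-yl]-3-(3-methylbut-2-en-1-yl)-4,6-bis(trimethylsilyloxy)cyclohexa-1,4-dien-1-yl}-3-methylbut-2-en-1-one (diastereomer mixture, not isolated) | COC1(O[Si](C)(C)C)C=C(O[Si](C)(C)C)C(CC=C(C)C)C(c2cc3ccc(OCOC)cc3o2)=C1C(=O)C=C(C)C | intermediate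
17 | 1-{2,4-dihydroxy-6-[6-(methoxymethoxy)-1-benzofuran-2-yl]-5-(3-methylbut-2-en-1-yl)phenyl}-3-methylbut-2-en-1-one | CC(C)=CCc1c(O)cc(O)c(C(=O)C=C(C)C)c1-c1cc2ccc(OCOC)cc2o1 | intermediate
18 | 7-hydroxy-5-[6-(methoxymethoxy)-1-benzofuran-2-yl]-2,2-dimethyl-6-(3-methylbut-2-en-1-yl)-2,3-dihydro-4H-chromen-4-one | CC(C)=CCc1c(O)cc2c(c1-c1cc3ccc(OCOC)cc3o1)C(=O)CC(C)(C)O2 | intermediate
19 | 5-[6-(methoxymethoxy)-1-benzofuran-2-yl]-2,2-dimethyl-6-(3-methylbut-2-en-1-yl)-3,4-dihydro-2H-chromene-4,7-diol (racemic) | CC(C)=CCc1c(O)cc2c(c1-c1cc3ccc(OCOC)cc3o1)C(O)CC(C)(C)O2 | intermediate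
20 | 5-[6-(methoxymethoxy)-1-benzofuran-2-yl]-2,2-dimethyl-6-(3-methylbut-2-en-1-yl)-2H-chromen-7-ol | CC(C)=CCc1c(O)cc2c(c1-c1cc3ccc(OCOC)cc3o1)C=CC(C)(C)O2 | intermediate
21 | cathafuran C, 5-(6-hydroxy-1-benzofuran-2-yl)-2,2-dimethyl-6-(3-methylbut-2-en-1-yl)-2H-chromen-7-ol (achiral) | CC(C)=CCc1c(O)cc2c(c1-c1cc3ccc(O)cc3o1)C=CC(C)(C)O2 | target

**Step count**

Total: 13 steps. Longest linear sequence: 10 steps (steps 1–5 and 9–13). The diene branch (steps 6–8) joins at step 9.

**Steps most likely to fail**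

Step 9. The cycloaddition may be outrun by thermal decay of the diene (silyl migration, protodesilylation). The alkyne carbon that must accept the hindered, prenyl-bearing diene terminus carries a donor benzofuran, and the cross-conjugated enone activates only moderately. Leakage into the [3+3] mode through diene C2 would give a regioisomeric salicylate.

The fallback sets out from alkyne 7 and diene 15 and returns at chromene 20. Alkyne 7 is lithiated (n-BuLi, THF, −78 °C) and formylated with DMF (inverse quench into aq. KH2PO4) to give 3-[6-(methoxymethoxy)-1-benzofuran-2-yl]prop-2-ynal F1, a smaller and more electrophilic dienophile. Heating it with 15 as in step 9 should give the cycloadduct 6-methoxy-2-[6-(methoxymethoxy)-1-benzofuran-2-yl]-3-(3-methylbut-2-en-1-yl)-4,6-bis(trimethylsilyloxy)cyclohexa-1,4-diene-1-carbaldehyde F2, which is not isolated. The same cold acidic work-up should then give 2,4-dihydroxy-6-[6-(methoxymethoxy)-1-benzofuran-2-yl]-5-(3-methylbut-2-en-1-yl)benzaldehyde F3. Excess (2-methylprop-1-enyl)magnesium bromide (THF, 0 °C) adds to the aldehyde to give 4-(1-hydroxy-3-methylbut-2-en-1-yl)-5-[6-(methoxymethoxy)-1-benzofuran-2-yl]-6-(3-methylbut-2-en-1-yl)benzene-1,3-diol F4. With catalytic PPTS in warm toluene this should lose water to the o-quinone methide 3-hydroxy-5-[6-(methoxymethoxy)-1-benzofuran-2-yl]-4-(3-methylbut-2-en-1-yl)-6-(3-methylbut-2-en-1-ylidene)cyclohexa-2,4-dien-1-one F5, not isolated, whose oxa-6π electrocyclisation closes the pyran and gives 20. Steps 10–12 are then bypassed.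

Step 11. Hydride delivery may stall because the first equivalent of LiAlH4 deprotonates the 7-OH, and the phenoxide, para to C4a, turns the peri-hindered C4 ketone into a vinylogous carboxylate. Alternatively the p-oxidobenzylic alkoxide may ionise to a quinone methide that is reduced further to the chroman.

The fallback sets out from chromanone 18 and returns at chromene 20. Silylation (TBSCl, imidazole, DMF) gives 7-{[tert-butyl(dimethyl)silyl]oxy}-5-[6-(methoxymethoxy)-1-benzofuran-2-yl]-2,2-dimethyl-6-(3-methylbut-2-en-1-yl)-2,3-dihydro-4H-chromen-4-one F6, in which the ketone is no longer conjugated to a phenoxide. NaBH4 (MeOH/THF, 0 °C) should then give 7-{[tert-butyl(dimethyl)silyl]oxy}-5-[6-(methoxymethoxy)-1-benzofuran-2-yl]-2,2-dimethyl-6-(3-methylbut-2-en-1-yl)-3,4-dihydro-2H-chromen-4-ol F7. PPTS in toluene at 60 °C dehydrates it to tert-butyl({5-[6-(methoxymethoxy)-1-benzofuran-2-yl]-2,2-dimethyl-6-(3-methylbut-2-en-1-yl)-2H-chromen-7-yl}oxy)dimethylsilane F8, and TBAF (THF, 0 °C) frees the 7-OH to give 20.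

Step 13. During acid cleavage of the MOM ether the prenyl alkene may be protonated and trapped by the neighbouring 7-OH (closure to a dihydropyran), or the electron-rich chromene may add methanol or oligomerise.

The fallback sets out from alkyne 7 and returns at the target 21. It moves the only strongly acidic step to a stage that has neither a prenylphenol nor a chromene.
- Protecting-group switch: the MOM ether of 7 is cleaved (HCl, MeOH, 40 °C) to 2-ethynyl-1-benzofuran-6-ol F9, which is silylated (TBSCl, imidazole, DMF) to tert-butyl[(2-ethynyl-1-benzofuran-6-yl)oxy]dimethylsilane F10.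
- Ynone: lithiation and addition to 8 as in step 4 give 1-(6-{[tert-butyl(dimethyl)silyl]oxy}-1-benzofuran-2-yl)-5-methylhex-4-en-1-yn-3-ol F11, and MnO2 gives 1-(6-{[tert-butyl(dimethyl)silyl]oxy}-1-benzofuran-2-yl)-5-methylhex-4-en-1-yn-3-one F12.
- Cycloaddition: reaction with 15 as in step 9 passes through the cycloadduct 1-{2-(6-{[tert-butyl(dimethyl)silyl]oxy}-1-benzofuran-2-yl)-6-methoxy-3-(3-methylbut-2-en-1-yl)-4,6-bis(trimethylsilyloxy)cyclohexa-1,4-dien-1-yl}-3-methylbut-2-en-1-one F13, not isolated, to 1-{6-(6-{[tert-butyl(dimethyl)silyl]oxy}-1-benzofuran-2-yl)-2,4-dihydroxy-5-(3-methylbut-2-en-1-yl)phenyl}-3-methylbut-2-en-1-one F14.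
- Endgame: K2CO3 in MeOH closes the pyranone as in step 10 and methanolyses the aryl silyl ether in the same flask, giving 7-hydroxy-5-(6-hydroxy-1-benzofuran-2-yl)-2,2-dimethyl-6-(3-methylbut-2-en-1-yl)-2,3-dihydro-4H-chromen-4-one F15. LiAlH4 as in step 11 gives 5-(6-hydroxy-1-benzofuran-2-yl)-2,2-dimethyl-6-(3-methylbut-2-en-1-yl)-3,4-dihydro-2H-chromene-4,7-diol F16, and PPTS as in step 12 gives 21 with no final deprotection.

**Further compounds**

F1 | step 9 | 3-[6-(methoxymethoxy)-1-benzofuran-2-yl]prop-2-ynal | O=CC#Cc1cc2ccc(OCOC)cc2o1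
F2 | step 9 | 6-methoxy-2-[6-(methoxymethoxy)-1-benzofuran-2-yl]-3-(3-methylbut-2-en-1-yl)-4,6-bis(trimethylsilyloxy)cyclohexa-1,4-diene-1-carbaldehyde | COC1(O[Si](C)(C)C)C=C(O[Si](C)(C)C)C(CC=C(C)C)C(c2cc3ccc(OCOC)cc3o2)=C1C=O
F3 | step 9 | 2,4-dihydroxy-6-[6-(methoxymethoxy)-1-benzofuran-2-yl]-5-(3-methylbut-2-en-1-yl)benzaldehyde | CC(C)=CCc1c(O)cc(O)c(C=O)c1-c1cc2ccc(OCOC)cc2o1
F4 | step 9 | 4-(1-hydroxy-3-methylbut-2-en-1-yl)-5-[6-(methoxymethoxy)-1-benzofuran-2-yl]-6-(3-methylbut-2-en-1-yl)benzene-1,3-diol (racemic) | CC(C)=CCc1c(O)cc(O)c(C(O)C=C(C)C)c1-c1cc2ccc(OCOC)cc2o1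
F5 | step 9 | 3-hydroxy-5-[6-(methoxymethoxy)-1-benzofuran-2-yl]-4-(3-methylbut-2-en-1-yl)-6-(3-methylbut-2-en-1-ylidene)cyclohexa-2,4-dien-1-one | O=C1C=C(O)C(CC=C(C)C)=C(c2cc3ccc(OCOC)cc3o2)C1=CC=C(C)C
F6 | step 11 | 7-{[tert-butyl(dimethyl)silyl]oxy}-5-[6-(methoxymethoxy)-1-benzofuran-2-yl]-2,2-dimethyl-6-(3-methylbut-2-en-1-yl)-2,3-dihydro-4H-chromen-4-one | CC(C)=CCc1c(O[Si](C)(C)C(C)(C)C)cc2c(c1-c1cc3ccc(OCOC)cc3o1)C(=O)CC(C)(C)O2
F7 | step 11 | 7-{[tert-butyl(dimethyl)silyl]oxy}-5-[6-(methoxymethoxy)-1-benzofuran-2-yl]-2,2-dimethyl-6-(3-methylbut-2-en-1-yl)-3,4-dihydro-2H-chromen-4-ol (racemic) | CC(C)=CCc1c(O[Si](C)(C)C(C)(C)C)cc2c(c1-c1cc3ccc(OCOC)cc3o1)C(O)CC(C)(C)O2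
F8 | step 11 | tert-butyl({5-[6-(methoxymethoxy)-1-benzofuran-2-yl]-2,2-dimethyl-6-(3-methylbut-2-en-1-yl)-2H-chromen-7-yl}oxy)dimethylsilane | CC(C)=CCc1c(O[Si](C)(C)C(C)(C)C)cc2c(c1-c1cc3ccc(OCOC)cc3o1)C=CC(C)(C)O2
F9 | step 13 | 2-ethynyl-1-benzofuran-6-ol | C#Cc1cc2ccc(O)cc2o1
F10 | step 13 | tert-butyl[(2-ethynyl-1-benzofuran-6-yl)oxy]dimethylsilane | C#Cc1cc2ccc(O[Si](C)(C)C(C)(C)C)cc2o1
F11 | step 13 | 1-(6-{[tert-butyl(dimethyl)silyl]oxy}-1-benzofuran-2-yl)-5-methylhex-4-en-1-yn-3-ol (racemic) | CC(C)=CC(O)C#Cc1cc2ccc(O[Si](C)(C)C(C)(C)C)cc2o1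
F12 | step 13 | 1-(6-{[tert-butyl(dimethyl)silyl]oxy}-1-benzofuran-2-yl)-5-methylhex-4-en-1-yn-3-one | CC(C)=CC(=O)C#Cc1cc2ccc(O[Si](C)(C)C(C)(C)C)cc2o1
F13 | step 13 | 1-{2-(6-{[tert-butyl(dimethyl)silyl]oxy}-1-benzofuran-2-yl)-6-methoxy-3-(3-methylbut-2-en-1-yl)-4,6-bis(trimethylsilyloxy)cyclohexa-1,4-dien-1-yl}-3-methylbut-2-en-1-one | COC1(O[Si](C)(C)C)C=C(O[Si](C)(C)C)C(CC=C(C)C)C(c2cc3ccc(O[Si](C)(C)C(C)(C)C)cc3o2)=C1C(=O)C=C(C)C
F14 | step 13 | 1-{6-(6-{[tert-butyl(dimethyl)silyl]oxy}-1-benzofuran-2-yl)-2,4-dihydroxy-5-(3-methylbut-2-en-1-yl)phenyl}-3-methylbut-2-en-1-one | CC(C)=CCc1c(O)cc(O)c(C(=O)C=C(C)C)c1-c1cc2ccc(O[Si](C)(C)C(C)(C)C)cc2o1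
F15 | step 13 | 7-hydroxy-5-(6-hydroxy-1-benzofuran-2-yl)-2,2-dimethyl-6-(3-methylbut-2-en-1-yl)-2,3-dihydro-4H-chromen-4-one | CC(C)=CCc1c(O)cc2c(c1-c1cc3ccc(O)cc3o1)C(=O)CC(C)(C)O2
F16 | step 13 | 5-(6-hydroxy-1-benzofuran-2-yl)-2,2-dimethyl-6-(3-methylbut-2-en-1-yl)-3,4-dihydro-2H-chromene-4,7-diol (racemic) | CC(C)=CCc1c(O)cc2c(c1-c1cc3ccc(O)cc3o1)C(O)CC(C)(C)O2
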